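The decamethylene tether is disconnected between C2 and C3, counted from the dimethoxyaryl ring, into a 2-(3,5-dimethoxyphenyl)ethyl unit and an 8-phenyloctyl unit. The key step exploits the benzylic C1–C2 ethylene unit on the 3,5-dimethoxybenzene ring as a latent vinyl group: 9-BBN adds anti-Markovnikov to 3,5-dimethoxystyrene, placing boron on C2, and the resulting B-alkyl-9-BBN is coupled in the same flask with (8-bromooctyl)benzene in a Pd/PCy3 alkyl–alkyl Suzuki–Miyaura reaction. One operation thus reduces the alkene and forges the sp3–sp3 C2–C3 bond, giving the target directly from two purchasable fragments; the precursor is a styrene, not a saturated chain.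

Key step: step 1

Remark: compounds 1 and 2 are assumed to be catalogue chemicals; the target has no stereocentre, so no stereocontrol is needed.

Step 1
Reactants: 1 3,5-dimethoxystyrene; 2 (8-bromooctyl)benzene
Product: 4 1,3-dimethoxy-5-(10-phenyldecyl)benzene, via trialkylborane 3 (not isolated)
Conditions: 1, 9-BBN (0.5 M in THF), 0 °C → rt; then 2, Pd(OAc)2 (4 mol %), PCy3 (8 mol %), K3PO4·H2O, THF, rt
Reagents that add atoms: none
Why: 9-BBN should add across the vinyl group through a four-centre syn transition state with boron on the terminal carbon, giving trialkylborane 3; Pd(0)/PCy3 then inserts into the primary C–Br bond of 2 by an SN2-type oxidative addition, the base-activated borate transfers its primary 2-arylethyl group to palladium, and reductive elimination forms the C(sp3)–C(sp3) bond. The closest known reaction type is the B-alkyl Suzuki–Miyaura coupling of alkyl-9-BBN reagents with unactivated primary alkyl bromides under Pd/trialkylphosphine catalysis, run in one pot after the hydroboration. No ring is closed and no stereocentre is created. The step needs anti-Markovnikov regioselectivity, which the bulk of 9-BBN and the unhindered terminal CH2 of the styrene secure; it needs transfer of the primary alkyl group in preference to the secondary bridgehead B–C bonds of the bicycle; and it needs reductive elimination to outrun β-hydride elimination, which the bulky, electron-rich PCy3 ligand favours. The aryl methyl ethers and both benzene rings should be inert to the borane, the base and Pd(0).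

Compound list
1 | 3,5-dimethoxystyrene (1-ethenyl-3,5-dimethoxybenzene) | COc1cc(C=C)cc(OC)c1 | starting material
2 | (8-bromooctyl)benzene | BrCCCCCCCCc1ccccc1 | starting material
3 | 9-[2-(3,5-dimethoxyphenyl)ethyl]-9-borabicyclo[3.3.1]nonane | COc1cc(CCB2C3CCCC2CCC3)cc(OC)c1 | intermediate
4 | 1,3-dimethoxy-5-(10-phenyldecyl)benzene | COc1cc(CCCCCCCCCCc2ccccc2)cc(OC)c1 | target

Total step count: 1
Longest linear sequence: 1 step

Steps most likely to fail: the route has a single step, so the ranking has one entry.

Step 1. Two processes could defeat the coupling. β-Hydride elimination from the alkylpalladium intermediates could outrun transmetalation and reductive elimination, returning styrene 1 and giving 8-phenyloct-1-ene. Alternatively, the borate could transfer its primary alkyl group too slowly, so that the bromide is consumed by reduction or homocoupling. The fallback makes the same C2–C3 bond by a radical pathway at the alkene oxidation level. It sets out from 1 together with 2. A visible-light palladium-catalysed alkyl Heck reaction (Pd(OAc)2, Xantphos, Cs2CO3, benzene, blue LEDs, rt) should generate the 8-phenyloctyl radical from 2 and add it to the terminal carbon of 1. β-Hydride elimination from the benzylic palladium species should then give (E)-1,3-dimethoxy-5-(10-phenyldec-1-en-1-yl)benzene F1. Hydrogenation of F1 (H2, 10 % Pd/C, EtOAc, rt) should saturate the alkene without touching the aryl ethers, and the fallback comes back to the route at 4.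

Further compounds
F1 | step 1 | (E)-1,3-dimethoxy-5-(10-phenyldec-1-en-1-yl)benzene | COc1cc(/C=C/CCCCCCCCc2ccccc2)cc(OC)c1
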